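All runs stem from a simulated flask for substances that don't exist, and the scatter is random.

**One step.** In a one-step world first order in second substrate, doubling that charge doubles the rate. Here the catalyst also has a round with starting material, so I compare two rates, and their ratio is my estimate of the factor asked for.

all flasks: free enzyme 17 µM

| run | starting material | second substrate | remark |
|---|---|---|---|
| dawn | 48 mM | 35.7 mM | run made earlier |
| noon | 75 mM | 35.7 mM | run made earlier |
| winter | 34 mM | 71 mM | run made earlier |
| flask | 34 mM | 35.7 mM |  |

| run | time / min | target / % |
|---|---|---|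
| dawn | 0.833 | 8 |
| dawn | 2.50 | 23 |
| dawn | 4.00 | 34 |
| dawn | 6.00 | 43 |
| dawn | 10.0 | 59 |
| noon | 2.00 | 15 |
| noon | 4.00 | 23 |
| noon | 5.00 | 25 |
| noon | 8.00 | 35 |
| noon | 10.0 | 36 |
| winter | 0.667 | 10 |
| winter | 1.33 | 18 |
| winter | 2.50 | 34 |
| winter | 5.00 | 63 |
| winter | 10.0 | 92 |

(standard deviation of a reading: 1.5 percentage points)

- apparent order in free enzyme when 10% of the starting material are converted (percent change of the rate of making target for one percent more free enzyme charged)
- factor on the rate of making target when 10% of the starting material are converted if second substrate is charged twice over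

**First rate.** The winter run has the flask's starting material and 71 mM of second substrate, close to the doubled charge of 71.4 mM. Its mean rate of making target up to its first reading is the stand-in rate 5.10 mM min⁻¹, and the scatter of that reading is worth 0.765 mM min⁻¹ of it.

**Second rate.** The flask itself is unread. The dawn run has the same second substrate and more starting material, and reads 4.61 mM min⁻¹. I expect the flask below that, so I expect a factor above 1.11, a ratio of two scattered readings and no bound.

**The forecast.** It takes 3.9 and 5.0 mM/min and gives 1.3 (1.15 to 1.5), and an order of 1 (0.93 to 1.1), noting “Enzyme is micromolar against millimolar substrates, so rate scales with enzyme”.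

**The result.** The flask gives a factor of 1.22 and an order of 1.0.

    starting material + free enzyme ⇌ first complex (K = 39.0 M⁻¹, k = 7690 M⁻¹ s⁻¹)
    first complex ⇌ loaded enzyme + first product (K = 0.0800 M, k = 24.0 s⁻¹)
    second substrate + loaded enzyme ⇌ second complex (K = 1300 M⁻¹, k = 427 M⁻¹ s⁻¹)
    second complex → free enzyme + target (k = 13.7 s⁻¹)
    first complex → spent catalyst (k = 5.76 × 10⁻⁴ s⁻¹)
    second substrate → decomposed reagent (k = 1.85 × 10⁻⁴ s⁻¹)

The flask's rate of making target at 10% conversion is 4.33 mM min⁻¹, reached at 0.752 min. Set on that rate, the stand-in rate read from the winter run gives a factor of 1.18.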